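The dihydropyran ring C is disconnected at C2–C3 and C4–C4a. A nickel-catalysed enantioselective arylalkylative [4+2] annulation should make both bonds at once: an aryl bromide of ring A carrying an ortho O–CH2–B(pin) arm (the four-atom unit C4a–C8a–O1–C2) adds across the terminal vinyl group (C3=C4) of an 8-vinyl-2,2-dimethylchromene that is ring B, and the ligand sets C3 as (R). The step exploits the ortho relationship of O1 and C4a on the resorcinol ring A and the benzylic character of C3. A second O–CH2–B(pin) group masks the 7-OH and is removed oxidatively at the end.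

Key step: step 9

Assumption: the sense of induction of the bis(oxazoline) ligand in step 9 cannot be derived from precedent on this substrate class; the (S,S)-ligand is written, and its enantiomer is used if a model run shows the opposite sense.

Step 1
Reactants: 1 4,6-dibromobenzene-1,3-diol
Product: 2 1,5-dibromo-2,4-bis(methoxymethoxy)benzene
Conditions: MOMCl, i-Pr2NEt, CH2Cl2, 0 °C to rt
Reagents that add atoms: chloromethyl methyl ether COCCl
Why: Acetal protection (O-alkylation) of both phenols gives ethers that tolerate organolithium chemistry and assist the later bromine–lithium exchange by chelation.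

Step 2
Reactants: 2 1,5-dibromo-2,4-bis(methoxymethoxy)benzene
Product: 4 1-bromo-2,4-bis(methoxymethoxy)-5-(3-methylbut-2-en-1-yl)benzene, via aryllithium 3 (not isolated)
Conditions: n-BuLi (1.05 equiv), THF, −78 °C; then CuI (10 mol%), prenyl bromide, −78 to 0 °C
Reagents that add atoms: 1-bromo-3-methylbut-2-ene CC(C)=CCBr
Why: Bromine–lithium exchange of the symmetrical dibromide should stop at the monolithium stage (a second exchange would give a dianion), and copper-catalysed allylic substitution at the primary carbon of prenyl bromide (SN2 mode) installs the linear prenyl group and desymmetrises the ring.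

Step 3
Reactants: 4 1-bromo-2,4-bis(methoxymethoxy)-5-(3-methylbut-2-en-1-yl)benzene
Product: 5 4-bromo-6-(3-methylbut-2-en-1-yl)benzene-1,3-diol
Conditions: HCl (3 M aq), MeOH, 45 °C
Reagents that add atoms: none
Why: Acid-catalysed transacetalisation to methanol (MOM cleavage) should free both phenols under conditions mild enough to leave the trisubstituted alkene untouched.

Step 4
Reactants: 5 4-bromo-6-(3-methylbut-2-en-1-yl)benzene-1,3-diol
Product: 6 2,2'-{[4-bromo-6-(3-methylbut-2-en-1-yl)-1,3-phenylene]bis(oxymethylene)}bis(4,4,5,5-tetramethyl-1,3,2-dioxaborolane)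
Conditions: ICH2B(pin) (2.4 equiv), K2CO3, MeCN, 50 °C
Reagents that add atoms: 2-(iodomethyl)-4,4,5,5-tetramethyl-1,3,2-dioxaborolane CC1(C)OB(CI)OC1(C)C
Why: Williamson-type O-alkylation of both phenoxides with the α-iodo boronate (attack at boron, then 1,2-migration with loss of iodide, a Matteson-type substitution) gives two aryloxymethyl boronates, one as the C2 arm ortho to bromine and one as an oxidatively removable mask of the 7-OH, so the two oxygens need not be told apart.

Step 5
Reactants: 7 2,4-dihydroxybenzaldehyde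
Product: 8 2-hydroxy-4-[(triisopropylsilyl)oxy]benzaldehyde
Conditions: TIPSCl (1.05 equiv), imidazole, CH2Cl2, 0 °C
Reagents that add atoms: chlorotriisopropylsilane CC(C)[Si](Cl)(C(C)C)C(C)C
Why: Selective O-silylation of the 4-OH is expected because the 2-OH is held in a hydrogen bond to the aldehyde and is much less nucleophilic.

Step 6
Reactants: 8 2-hydroxy-4-[(triisopropylsilyl)oxy]benzaldehyde
Product: 9 2-[(2-methylbut-3-yn-2-yl)oxy]-4-[(triisopropylsilyl)oxy]benzaldehyde
Conditions: 3-chloro-3-methylbut-1-yne, DBU, CuCl2·2H2O (1 mol%), MeCN, 0 °C to rt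
Reagents that add atoms: 3-chloro-3-methylbut-1-yne CC(C)(Cl)C#C
Why: Copper-catalysed propargylic substitution of the tertiary propargylic chloride by the phenoxide (O-alkylation through a copper acetylide/allenylidene) should etherify the remaining hindered phenol without touching the aldehyde or the silyl ether.

Step 7
Reactants: 9 2-[(2-methylbut-3-yn-2-yl)oxy]-4-[(triisopropylsilyl)oxy]benzaldehyde
Product: 11 2,2-dimethyl-5-[(triisopropylsilyl)oxy]-2H-chromene-8-carbaldehyde, via allenylphenol 10 (not isolated)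
Conditions: N,N-diethylaniline, 190 °C
Reagents that add atoms: none
Why: Thermal aromatic propargyl Claisen rearrangement ([3,3]) to the only free ortho position, tautomerisation to the allenylphenol, 1,5-hydrogen shift and oxa-6π electrocyclisation should give the 2,2-dimethyl-2H-chromene fused at the carbon between the two oxygens.

Step 8
Reactants: 11 2,2-dimethyl-5-[(triisopropylsilyl)oxy]-2H-chromene-8-carbaldehyde
Product: 13 [(8-ethenyl-2,2-dimethyl-2H-chromen-5-yl)oxy]triisopropylsilane, via phosphorus ylide 12 (not isolated)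
Conditions: Ph3PCH3Br, KOt-Bu, THF, 0 °C to rt
Reagents that add atoms: methyltriphenylphosphonium bromide C[P+](c1ccccc1)(c1ccccc1)c1ccccc1.[Br-]
Why: Wittig methylenation of the aryl aldehyde gives the monosubstituted vinylarene that serves as the C3=C4 partner.

Step 9
Reactants: 6 ring A bromide bis(boronate); 13 [(8-ethenyl-2,2-dimethyl-2H-chromen-5-yl)oxy]triisopropylsilane (1.3 equiv)
Product: 14 triisopropyl[(8-{(3R)-6-(3-methylbut-2-en-1-yl)-7-[(4,4,5,5-tetramethyl-1,3,2-dioxaborolan-2-yl)methoxy]-3,4-dihydro-2H-chromen-3-yl}-2,2-dimethyl-2H-chromen-5-yl)oxy]silane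
Conditions: Ni(cod)2 (10 mol%), (4S,4'S)-4,4'-di(propan-2-yl)-4,4',5,5'-tetrahydro-2,2'-bioxazole (12 mol%), K3PO4, H2O (5 equiv), 1,4-dioxane, 60 °C
Reagents that add atoms: none
Why: Proposed new method: zerovalent nickel inserts into the C–Br bond of 6, the aryl–nickel species adds across the vinyl group of 13 in the Heck sense (aryl carbon to the terminal CH2, nickel to the benzylic carbon as an η3-benzyl that resists β-hydride elimination), the hydroxide-activated ortho O–CH2–B(pin) arm then transmetalates intramolecularly to a seven-membered oxanickelacycle, and C(sp3)–C(sp3) reductive elimination forms the CH2–CH bond. The closest known reaction types are the nickel-catalysed three-component 1,2-diarylation and arylalkylation of vinylarenes with aryl halides and organoboron or organozinc reagents and the nickel/bis(oxazoline) enantioconvergent alkylation of secondary benzylic nickel species; the new element is that the alkyl nucleophile is an α-aryloxymethyl boronate tethered to the aryl halide, so the two couplings amount to a formal [4+2] annulation. Ring C is closed in the second event by a six-membered-ring-forming reductive elimination from the seven-membered nickelacycle, the first C–C bond (C4–C4a) being intermolecular. The new stereocenter C3 is set under ligand control: the η3-benzyl nickel intermediate should epimerise quickly, and the chiral bis(oxazoline) selects the diastereomeric transition state of reductive elimination that leads to (R). The step needs regioselectivity (aryl to CH2), secured by benzylic stabilisation of the insertion product, and chemoselectivity, secured because only the monosubstituted vinyl group inserts while the prenyl and chromene double bonds are tri- and 1,2-disubstituted, and because the second O–CH2–B(pin) group has no neighbouring C–Ni bond and cannot cyclise.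

Step 10
Reactants: 14 boryl-methyl ether / silyl ether protected (3R)-isoflavan
Product: 17 8-[(3R)-7-hydroxy-6-(3-methylbut-2-en-1-yl)-3,4-dihydro-2H-chromen-3-yl]-2,2-dimethyl-2H-chromen-5-ol, via hemiformal 15 (not isolated), via silyl ether phenol 16 (not isolated)
Conditions: NaBO3·4H2O, THF/H2O, rt; then TBAF, THF, 0 °C to rt
Reagents that add atoms: none
Why: Perborate oxidation of the C–B bond gives an aryl hemiformal that collapses to the phenol and formaldehyde, and fluoride then cleaves the aryl silyl ether (desilylation); neither reagent should touch the prenyl or chromene double bonds or the C3 stereocenter.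

Compound list
1 | 4,6-dibromobenzene-1,3-diol | Oc1cc(O)c(Br)cc1Br | starting material
2 | 1,5-dibromo-2,4-bis(methoxymethoxy)benzene | COCOc1cc(OCOC)c(Br)cc1Br | intermediate
3 | [5-bromo-2,4-bis(methoxymethoxy)phenyl]lithium | [Li]c1cc(Br)c(OCOC)cc1OCOC | intermediate
4 | 1-bromo-2,4-bis(methoxymethoxy)-5-(3-methylbut-2-en-1-yl)benzene | CC(C)=CCc1cc(Br)c(OCOC)cc1OCOC | intermediate
5 | 4-bromo-6-(3-methylbut-2-en-1-yl)benzene-1,3-diol | CC(C)=CCc1cc(Br)c(O)cc1O | intermediate
6 | 2,2'-{[4-bromo-6-(3-methylbut-2-en-1-yl)-1,3-phenylene]bis(oxymethylene)}bis(4,4,5,5-tetramethyl-1,3,2-dioxaborolane) | CC(C)=CCc1cc(Br)c(OCB2OC(C)(C)C(C)(C)O2)cc1OCB1OC(C)(C)C(C)(C)O1 | intermediate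
7 | 2,4-dihydroxybenzaldehyde | O=Cc1ccc(O)cc1O | starting material
8 | 2-hydroxy-4-[(triisopropylsilyl)oxy]benzaldehyde | O=Cc1ccc(O[Si](C(C)C)(C(C)C)C(C)C)cc1O | intermediate
9 | 2-[(2-methylbut-3-yn-2-yl)oxy]-4-[(triisopropylsilyl)oxy]benzaldehyde | C#CC(C)(C)Oc1cc(O[Si](C(C)C)(C(C)C)C(C)C)ccc1C=O | intermediate
10 | 2-hydroxy-3-(3-methylbuta-1,2-dien-1-yl)-4-[(triisopropylsilyl)oxy]benzaldehyde | O=Cc1ccc(O[Si](C(C)C)(C(C)C)C(C)C)c(C=C=C(C)C)c1O | intermediate
11 | 2,2-dimethyl-5-[(triisopropylsilyl)oxy]-2H-chromene-8-carbaldehyde | O=Cc1ccc(O[Si](C(C)C)(C(C)C)C(C)C)c2c1OC(C)(C)C=C2 | intermediate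
12 | methylidenetriphenylphosphorane | C=P(c1ccccc1)(c1ccccc1)c1ccccc1 | intermediate
13 | [(8-ethenyl-2,2-dimethyl-2H-chromen-5-yl)oxy]triisopropylsilane | C=Cc1ccc(O[Si](C(C)C)(C(C)C)C(C)C)c2c1OC(C)(C)C=C2 | intermediate
14 | triisopropyl[(8-{(3R)-6-(3-methylbut-2-en-1-yl)-7-[(4,4,5,5-tetramethyl-1,3,2-dioxaborolan-2-yl)methoxy]-3,4-dihydro-2H-chromen-3-yl}-2,2-dimethyl-2H-chromen-5-yl)oxy]silane | CC(C)=CCc1cc2c(cc1OCB1OC(C)(C)C(C)(C)O1)OC[C@@H](c1ccc(O[Si](C(C)C)(C(C)C)C(C)C)c3c1OC(C)(C)C=C3)C2 | intermediate
15 | {[(3R)-3-{2,2-dimethyl-5-[(triisopropylsilyl)oxy]-2H-chromen-8-yl}-6-(3-methylbut-2-en-1-yl)-3,4-dihydro-2H-chromen-7-yl]oxy}methanol | CC(C)=CCc1cc2c(cc1OCO)OC[C@@H](c1ccc(O[Si](C(C)C)(C(C)C)C(C)C)c3c1OC(C)(C)C=C3)C2 | intermediate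
16 | (3R)-3-{2,2-dimethyl-5-[(triisopropylsilyl)oxy]-2H-chromen-8-yl}-6-(3-methylbut-2-en-1-yl)-3,4-dihydro-2H-chromen-7-ol | CC(C)=CCc1cc2c(cc1O)OC[C@@H](c1ccc(O[Si](C(C)C)(C(C)C)C(C)C)c3c1OC(C)(C)C=C3)C2 | intermediate
17 | 8-[(3R)-7-hydroxy-6-(3-methylbut-2-en-1-yl)-3,4-dihydro-2H-chromen-3-yl]-2,2-dimethyl-2H-chromen-5-ol | CC(C)=CCc1cc2c(cc1O)OC[C@@H](c1ccc(O)c3c1OC(C)(C)C=C3)C2 | target

Total step count: 10 (steps 1–4 build the ring A partner, steps 5–8 the ring B partner, steps 9–10 join and unmask).
Longest linear sequence: 6 steps (1, 2, 3, 4, 9, 10 or 5, 6, 7, 8, 9, 10).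

Steps most likely to fail

1. Step 9 (Proposed new method). The benzylic nickel intermediate may undergo β-hydride elimination (a Heck-type outcome). Transfer of the oxymethyl arm from boron to nickel may be too slow. Transmetalation may precede insertion, followed by insertion into the Ni–CH2 bond, which gives the regioisomeric annulation. Enantioselection may be low. Fallback with known chemistry, setting out from 13 and 4 and coming back at 16: 13 is hydroborated at the vinyl group with 9-BBN and oxidised (NaBO3) to 2-{2,2-dimethyl-5-[(triisopropylsilyl)oxy]-2H-chromen-8-yl}ethanol F1. This is oxidised (TEMPO cat., PhI(OAc)2, MeCN/H2O) to the arylacetic acid F2, which is joined through its pivalic mixed anhydride to lithiated (R)-4-benzyloxazolidin-2-one to give the N-acyl oxazolidinone F3. In parallel, 4 is converted by bromine–lithium exchange and DMF into 2,4-bis(methoxymethoxy)-5-(3-methylbut-2-en-1-yl)benzaldehyde F4, reduced (NaBH4) to the benzylic alcohol F5 and turned into the benzylic bromide F6 (MsCl, Et3N; then LiBr). Evans alkylation of the sodium enolate of F3 (NaHMDS, THF, −78 °C) with F6 should give the alkylated imide F7, the (R) centre being set by the auxiliary. LiBH4 removes the auxiliary to give the primary alcohol F8. Dilute HCl in MeOH removes both MOM groups to give the resorcinol alcohol F9. Mitsunobu ring closure (PPh3, DIAD, THF) of the primary alcohol onto the ortho phenol then gives 16, and the fluoride stage of step 10 completes the synthesis.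

2. Step 3. Acid may promote cyclisation of the prenyl group onto the neighbouring phenol or addition of HCl across the alkene. Fallback, setting out from 1 and coming back at 5: 1 is protected as the bis[2-(trimethylsilyl)ethoxymethyl] ether, 1,5-dibromo-2,4-bis{[2-(trimethylsilyl)ethoxy]methoxy}benzene F10 (SEMCl, i-Pr2NEt). The same bromine–lithium exchange and copper-catalysed prenylation give the prenylated bromide F11. Both groups are then removed without acid by fluoride (TBAF, DMPU, 80 °C), which gives 5.

3. Step 6. O-alkylation of the hydrogen-bonded, hindered phenol with a tertiary propargylic chloride may be sluggish, and the chloride may eliminate instead. Fallback, setting out from 8 and coming back at 11: the chromene is built in one operation by condensation of 8 with 3-methylbut-2-enal in the presence of PhB(OH)2 and AcOH in toluene at reflux (ortho-specific condensation, dehydration and oxa-6π electrocyclisation). This gives 11 directly and bypasses 9 and step 7.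

Further compounds
F1 | step 9 | 2-{2,2-dimethyl-5-[(triisopropylsilyl)oxy]-2H-chromen-8-yl}ethanol | OCCc1ccc(O[Si](C(C)C)(C(C)C)C(C)C)c2c1OC(C)(C)C=C2
F2 | step 9 | {2,2-dimethyl-5-[(triisopropylsilyl)oxy]-2H-chromen-8-yl}acetic acid | OC(=O)Cc1ccc(O[Si](C(C)C)(C(C)C)C(C)C)c2c1OC(C)(C)C=C2
F3 | step 9 | (4R)-4-benzyl-3-({2,2-dimethyl-5-[(triisopropylsilyl)oxy]-2H-chromen-8-yl}acetyl)oxazolidin-2-one | O=C(Cc1ccc(O[Si](C(C)C)(C(C)C)C(C)C)c2c1OC(C)(C)C=C2)N1[C@H](Cc2ccccc2)COC1=O
F4 | step 9 | 2,4-bis(methoxymethoxy)-5-(3-methylbut-2-en-1-yl)benzaldehyde | CC(C)=CCc1cc(C=O)c(OCOC)cc1OCOC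
F5 | step 9 | [2,4-bis(methoxymethoxy)-5-(3-methylbut-2-en-1-yl)phenyl]methanol | CC(C)=CCc1cc(CO)c(OCOC)cc1OCOC
F6 | step 9 | 1-(bromomethyl)-2,4-bis(methoxymethoxy)-5-(3-methylbut-2-en-1-yl)benzene | CC(C)=CCc1cc(CBr)c(OCOC)cc1OCOC
F7 | step 9 | (4R)-4-benzyl-3-[(2R)-3-[2,4-bis(methoxymethoxy)-5-(3-methylbut-2-en-1-yl)phenyl]-2-{2,2-dimethyl-5-[(triisopropylsilyl)oxy]-2H-chromen-8-yl}propanoyl]oxazolidin-2-one | O=C([C@H](Cc1cc(CC=C(C)C)c(OCOC)cc1OCOC)c1ccc(O[Si](C(C)C)(C(C)C)C(C)C)c2c1OC(C)(C)C=C2)N1[C@H](Cc2ccccc2)COC1=O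
F8 | step 9 | (2R)-3-[2,4-bis(methoxymethoxy)-5-(3-methylbut-2-en-1-yl)phenyl]-2-{2,2-dimethyl-5-[(triisopropylsilyl)oxy]-2H-chromen-8-yl}propan-1-ol | OC[C@@H](c1ccc(O[Si](C(C)C)(C(C)C)C(C)C)c2c1OC(C)(C)C=C2)Cc1cc(CC=C(C)C)c(OCOC)cc1OCOC
F9 | step 9 | 4-[(2R)-2-{2,2-dimethyl-5-[(triisopropylsilyl)oxy]-2H-chromen-8-yl}-3-hydroxypropyl]-6-(3-methylbut-2-en-1-yl)benzene-1,3-diol | OC[C@@H](c1ccc(O[Si](C(C)C)(C(C)C)C(C)C)c2c1OC(C)(C)C=C2)Cc1cc(CC=C(C)C)c(O)cc1O
F10 | step 3 | 1,5-dibromo-2,4-bis{[2-(trimethylsilyl)ethoxy]methoxy}benzene | C[Si](C)(C)CCOCOc1cc(OCOCC[Si](C)(C)C)c(Br)cc1Br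
F11 | step 3 | 1-bromo-5-(3-methylbut-2-en-1-yl)-2,4-bis{[2-(trimethylsilyl)ethoxy]methoxy}benzene | CC(C)=CCc1cc(Br)c(OCOCC[Si](C)(C)C)cc1OCOCC[Si](C)(C)C
F0 | step 6 | none | none
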